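Atoms carry labdane numbers (ring A: C1–C5 and C10; ring B: C5–C10; carboxyl carbon C17 on C8). The route rests on opening ring B at the C6–C7 bond. In the key step a vinyl radical at C7, generated from a dibromomethylene group on C8, adds 6-endo to the CH2 terminus (C6) of an exocyclic C5=C6 alkene on ring A; one operation closes ring B, keeps C7=C8 conjugated to the C17 ester and sets the trans C5–H ring fusion. It exploits the 1,1-disubstituted C5=C6 alkene flanked by the quaternary C4 and C10. The precursor, a monocyclic dibromoacrylate, comes from an enantioselective Gosteli–Claisen rearrangement that sets C9 and C10.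

Key step: step 8

Remark: the sense of asymmetric induction in step 6 is assigned from the square-planar chelate model of the copper bis(oxazoline) catalyst; should it prove opposite, the (R,R)-ligand is used.

Step 1
Reactants: 1 geranyl acetate
Product: 2 (2E)-3-methyl-6-oxohex-2-en-1-yl acetate
Conditions: O3 (1 equiv), CH2Cl2, pyridine (cat.), −78 °C; then Me2S, −78 °C to rt
Reagents that add atoms: ozone, [O-][O+]=O
Why: Chemoselective ozonolysis, in which the electron-rich 6,7-alkene should react far faster than the 2,3-alkene deactivated by the allylic acetate, so that only the isopropylidene end is cleaved and the (E)-allylic acetate survives; no stereocenter is formed.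

Step 2
Reactants: 3 β-cyclocitral
Product: 4 β-cyclogeraniol, (2,6,6-trimethylcyclohex-1-en-1-yl)methanol
Conditions: NaBH4, MeOH, 0 °C
Reagents that add atoms: none
Why: Borohydride 1,2-reduction of the hindered enal (carbonyl hydride reduction) should give the primary allylic alcohol cleanly; no stereocenter is formed.

Step 3
Reactants: 5 triethyl phosphonoacetate
Product: 6 ethyl 2-diazo-2-(diethoxyphosphoryl)acetate
Conditions: NaH, THF, 0 °C; then 4-acetamidobenzenesulfonyl azide, 0 °C to rt
Reagents that add atoms: 4-acetamidobenzenesulfonyl azide, CC(=O)Nc1ccc(cc1)S(=O)(=O)N=[N+]=[N-]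
Why: Regitz diazo transfer from the sulfonyl azide to the sodium phosphonoacetate carbanion is the standard entry to diazophosphonoacetates; no stereocenter is formed.

Step 4
Reactants: 4 β-cyclogeraniol; 6 ethyl 2-diazo-2-(diethoxyphosphoryl)acetate
Product: 7 ethyl 2-(diethoxyphosphoryl)-2-[(2,6,6-trimethylcyclohex-1-en-1-yl)methoxy]acetate (racemic)
Conditions: Rh2(OAc)4 (1 mol %), toluene, 80 °C
Reagents that add atoms: none
Why: Rhodium-carbenoid O–H insertion into the primary allylic alcohol should outrun cyclopropanation of the tetrasubstituted ring alkene; the new α-carbon stereocenter is racemic and is destroyed in step 5.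

Step 5
Reactants: 7 the α-allyloxy phosphonate; 2 (2E)-3-methyl-6-oxohex-2-en-1-yl acetate
Product: 8 ethyl (2E,6E)-8-acetoxy-6-methyl-2-[(2,6,6-trimethylcyclohex-1-en-1-yl)methoxy]octa-2,6-dienoate
Conditions: LiN(SiMe3)2, THF, −78 °C; then 2, −78 °C to rt; chromatographic separation of the (E)-isomer
Reagents that add atoms: none
Why: Horner–Wadsworth–Emmons olefination of the α-alkoxy phosphonate anion builds the trisubstituted enol ether as an expected E/Z mixture, from which the (2E)-isomer (side chain cis to the ester) is separated because only it places the side chain equatorial in the chair transition state of step 6.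

Step 6
Reactants: 8 the (2E)-allyl vinyl ether
Product: 9 ethyl (3R,6E)-8-acetoxy-6-methyl-2-oxo-3-[(1R)-1,3,3-trimethyl-2-methylidenecyclohexyl]oct-6-enoate
Conditions: [Cu((S,S)-tBu-box)(H2O)2](SbF6)2 (10 mol %; tBu-box = 2,2'-(propane-2,2-diyl)bis[4-tert-butyl-4,5-dihydrooxazole]), CH2Cl2, 4 Å molecular sieves, rt
Reagents that add atoms: none
Why: Catalytic enantioselective Gosteli–Claisen rearrangement, in which chelation of the ether and ester oxygens to the cationic divalent copper complex accelerates the [3,3]-shift and shields one face of the vinyl ether so that C9 should form as (R), while the chair transition state (side chain equatorial, C10 methyl axial by the ring-fixed allyl geometry) relays this to the quaternary C10 and leaves the exocyclic C5=C6 alkene.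

Step 7
Reactants: 9 the α-keto ester
Product: 10 ethyl (3R,6E)-8-acetoxy-2-(dibromomethylidene)-6-methyl-3-[(1R)-1,3,3-trimethyl-2-methylidenecyclohexyl]oct-6-enoate
Conditions: CBr4, PPh3, Zn, CH2Cl2, 0 °C to rt
Reagents that add atoms: carbon tetrabromide, BrC(Br)(Br)Br
Why: Ramirez (Corey–Fuchs-type) dibromo-olefination of the activated ketone of the α-keto ester runs under non-basic conditions, so the acidic C9–H next to the ketone should not epimerise; no new stereocenter is formed.

Step 8
Reactants: 10 the dibromoacrylate
Product: 12 ethyl (1R,4aS,8aS)-1-[(3E)-5-acetoxy-3-methylpent-3-en-1-yl]-5,5,8a-trimethyl-1,4,4a,5,6,7,8,8a-octahydronaphthalene-2-carboxylate, via ring-closed C7-bromo enoate 11 (not isolated)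
Conditions: Bu3SnH (3 equiv, syringe pump), azobisisobutyronitrile (0.2 equiv), benzene (0.005 M), 80 °C
Reagents that add atoms: none
Why: A stannyl radical abstracts one bromine of the dibromomethylene group to give a σ-type 1-bromovinyl radical at C7, which adds to the unhindered CH2 terminus (C6) of the exocyclic C5=C6 alkene; the tertiary C5 radical takes a hydrogen atom from Bu3SnH, and a second stannyl radical then removes the remaining vinylic bromine of 11, whose ring vinyl radical is reduced to the C7–H enoate. The closest known reaction type is the Stork tin-hydride vinyl-radical cyclization of bromoalkenes, here run on a gem-dibromoalkene. Ring B is closed in the 6-endo-trig mode; a 5-exo attack at C5, hindered by the quaternary C4 and C10, would feed the same C5 radical through the known 3-exo closure and reopening (homoallyl–cyclopropylcarbinyl rearrangement). The new stereocenter C5 is set in the hydrogen-atom transfer, the stannane approaching axially from the face opposite the axial C10 and C4 methyl groups to give the trans ring fusion, while C9 and C10 are untouched. The step needs cyclization to beat direct reduction, 1,5-hydrogen transfer from the allylic C12–H and attack on the C13=C14 alkene; slow addition of the stannane at high dilution and the Thorpe–Ingold effect of C10 should secure this. Because the vinyl radical loses its geometry, either bromine and any monobromide formed by early reduction lead to the same ring closure.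

Step 9
Reactants: 12 the bicyclic ethyl ester acetate
Product: 13 (1R,4aS,8aS)-1-[(3E)-5-hydroxy-3-methylpent-3-en-1-yl]-5,5,8a-trimethyl-1,4,4a,5,6,7,8,8a-octahydronaphthalene-2-carboxylic acid
Conditions: KOH, EtOH/H2O (4:1), 80 °C; then aqueous HCl to pH 3
Reagents that add atoms: potassium hydroxide, [K+].[OH-]
Why: Saponification (acyl substitution by hydroxide) cleaves the primary acetate and, on heating, the hindered conjugated ethyl ester; the conjugated C7=C8 position is the thermodynamic one and C9–H is not acidic, so no stereocenter should be affected.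

Step 10
Reactants: 13 the hydroxy acid
Product: 14 (1R,4aS,8aS)-5,5,8a-trimethyl-1-[(3E)-3-methyl-5-(2-methylpropanoyloxy)pent-3-en-1-yl]-1,4,4a,5,6,7,8,8a-octahydronaphthalene-2-carboxylic acid (target)
Conditions: isobutyric anhydride (1.2 equiv), pyridine, 4-(dimethylamino)pyridine (cat.), CH2Cl2, 0 °C; then aqueous NaHCO3/THF, acidify
Reagents that add atoms: isobutyric anhydride, CC(C)C(=O)OC(=O)C(C)C
Why: Nucleophile-catalysed O-acylation (nucleophilic acyl substitution) of the primary allylic alcohol should be much faster than reaction at the hindered carboxylic acid, and any mixed anhydride is hydrolysed in the bicarbonate work-up; no stereocenter is touched.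

Compound list
1 | geranyl acetate, (2E)-3,7-dimethylocta-2,6-dien-1-yl acetate | CC(C)=CCC/C(C)=C/COC(C)=O | starting material
2 | (2E)-3-methyl-6-oxohex-2-en-1-yl acetate | O=CCC/C(C)=C/COC(C)=O | intermediate
3 | β-cyclocitral, 2,6,6-trimethylcyclohex-1-ene-1-carbaldehyde | CC1=C(C=O)C(C)(C)CCC1 | starting material
4 | β-cyclogeraniol, (2,6,6-trimethylcyclohex-1-en-1-yl)methanol | CC1=C(CO)C(C)(C)CCC1 | intermediate
5 | triethyl phosphonoacetate | CCOC(=O)CP(=O)(OCC)OCC | starting material
6 | ethyl 2-diazo-2-(diethoxyphosphoryl)acetate | CCOC(=O)C(=[N+]=[N-])P(=O)(OCC)OCC | intermediate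
7 | ethyl 2-(diethoxyphosphoryl)-2-[(2,6,6-trimethylcyclohex-1-en-1-yl)methoxy]acetate (racemic) | CCOC(=O)C(OCC1=C(C)CCCC1(C)C)P(=O)(OCC)OCC | intermediate
8 | ethyl (2E,6E)-8-acetoxy-6-methyl-2-[(2,6,6-trimethylcyclohex-1-en-1-yl)methoxy]octa-2,6-dienoate | CCOC(=O)/C(OCC1=C(C)CCCC1(C)C)=C\CC/C(C)=C/COC(C)=O | intermediate
9 | ethyl (3R,6E)-8-acetoxy-6-methyl-2-oxo-3-[(1R)-1,3,3-trimethyl-2-methylidenecyclohexyl]oct-6-enoate | CCOC(=O)C(=O)[C@H](CC/C(C)=C/COC(C)=O)[C@@]1(C)CCCC(C)(C)C1=C | intermediate
10 | ethyl (3R,6E)-8-acetoxy-2-(dibromomethylidene)-6-methyl-3-[(1R)-1,3,3-trimethyl-2-methylidenecyclohexyl]oct-6-enoate | CCOC(=O)C(=C(Br)Br)[C@H](CC/C(C)=C/COC(C)=O)[C@@]1(C)CCCC(C)(C)C1=C | intermediate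
11 | ethyl (1R,4aS,8aS)-1-[(3E)-5-acetoxy-3-methylpent-3-en-1-yl]-3-bromo-5,5,8a-trimethyl-1,4,4a,5,6,7,8,8a-octahydronaphthalene-2-carboxylate | C/C(=C\COC(C)=O)CC[C@H]1C(C(=O)OCC)=C(Br)C[C@H]2C(C)(C)CCC[C@]12C | intermediate (not isolated)
12 | ethyl (1R,4aS,8aS)-1-[(3E)-5-acetoxy-3-methylpent-3-en-1-yl]-5,5,8a-trimethyl-1,4,4a,5,6,7,8,8a-octahydronaphthalene-2-carboxylate | C/C(=C\COC(C)=O)CC[C@H]1C(C(=O)OCC)=CC[C@H]2C(C)(C)CCC[C@]12C | intermediate
13 | (1R,4aS,8aS)-1-[(3E)-5-hydroxy-3-methylpent-3-en-1-yl]-5,5,8a-trimethyl-1,4,4a,5,6,7,8,8a-octahydronaphthalene-2-carboxylic acid | C/C(=C\CO)CC[C@H]1C(C(=O)O)=CC[C@H]2C(C)(C)CCC[C@]12C | intermediate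
14 | (1R,4aS,8aS)-5,5,8a-trimethyl-1-[(3E)-3-methyl-5-(2-methylpropanoyloxy)pent-3-en-1-yl]-1,4,4a,5,6,7,8,8a-octahydronaphthalene-2-carboxylic acid | C/C(=C\COC(=O)C(C)C)CC[C@H]1C(C(=O)O)=CC[C@H]2C(C)(C)CCC[C@]12C | target

Total step count: 10. Longest linear sequence: 8 steps (from 3 through steps 2 and 4–10, or equally from 5 through steps 3–10).

Steps most likely to fail

Step 6. The Lewis acid may ionise the allylic C–O bond (a stabilised tertiary allylic cation can form from the ring A allyl unit), giving a stepwise shift with loss of stereocontrol. Face discrimination may also be poor at the hindered, fully substituted allyl terminus. The fallback gives up asymmetric catalysis for resolution. Setting out from 8, the rearrangement is run thermally without catalyst (toluene, 100 °C); it should still be diastereoselective through the chair transition state but gives a racemate. The enantiomers are then separated by preparative chromatography on a cellulose tris(3,5-dimethylphenylcarbamate) stationary phase, removing the enantiomeric keto ester F1. The route is rejoined at 9.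

Step 8. The vinyl radical may be reduced before it cyclises, may shift a hydrogen from the allylic C12 position, or may attack the side-chain alkene; hydrogen delivery to C5 may also show poor facial selectivity. The fallback replaces the radical closure by an organometallic one. Setting out from 10, the exocyclic C5=C6 alkene is hydroborated with 9-borabicyclo[3.3.1]nonane (THF, 0 °C to rt), which puts boron on C6 and hydrogen on C5 from the face opposite the C10 methyl, giving the C6 alkylborane F2. An intramolecular B-alkyl Suzuki–Miyaura coupling with the bromine cis to C9 (PdCl2(dppf), dppf = 1,1'-bis(diphenylphosphino)ferrocene; AsPh3, Cs2CO3, DMF/H2O, rt to 50 °C) then forms the C6–C7 bond and gives 11, here isolated. Hydrodebromination of 11 with Pd(PPh3)4 and Bu3SnH (THF, rt) returns the route at 12.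

Step 7. Olefination of the ketone, hindered by the branched C9 and the neighbouring quaternary C10, may stall with the weakly nucleophilic dibromo ylide. The fallback uses the more reactive non-stabilised ylide. Setting out from 9, Wittig bromomethylenation with Ph3P=CHBr (from (bromomethyl)triphenylphosphonium bromide and KN(SiMe3)2, THF, −78 °C, ketone added to the ylide to limit enolisation at C9) gives the monobromoacrylate F3 as an E/Z mixture. Both isomers give the same rapidly inverting C7 vinyl radical under the conditions of step 8 (2 equiv less stannane), so the cyclisation leads directly to 12, where the route is rejoined.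

Further compounds
F1 | step 6 | ethyl (3S,6E)-8-acetoxy-6-methyl-2-oxo-3-[(1S)-1,3,3-trimethyl-2-methylidenecyclohexyl]oct-6-enoate (enantiomer of 9) | CCOC(=O)C(=O)[C@@H](CC/C(C)=C/COC(C)=O)[C@]1(C)CCCC(C)(C)C1=C
F2 | step 8 | ethyl (3R,6E)-8-acetoxy-3-[(1S,2S)-2-(9-borabicyclo[3.3.1]nonan-9-ylmethyl)-1,3,3-trimethylcyclohexyl]-2-(dibromomethylidene)-6-methyloct-6-enoate | CCOC(=O)C(=C(Br)Br)[C@H](CC/C(C)=C/COC(C)=O)[C@@]1(C)CCCC(C)(C)[C@@H]1CB1C2CCCC1CCC2
F3 | step 7 | ethyl (3R,6E)-8-acetoxy-2-(bromomethylidene)-6-methyl-3-[(1R)-1,3,3-trimethyl-2-methylidenecyclohexyl]oct-6-enoate (E/Z mixture at the bromoalkene) | CCOC(=O)C(=CBr)[C@H](CC/C(C)=C/COC(C)=O)[C@@]1(C)CCCC(C)(C)C1=C
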